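A direct plan would take rings A and B as finished arenes and close ring C last, at oxygen.
It would formylate 3,4,5-trimethoxyphenol A1, brominate, methoxylate with NaOMe and CuBr to 2-hydroxy-3,4,5,6-tetramethoxybenzaldehyde A2, and silylate A2 to its tert-butyldimethylsilyl ether A3.
It would couple A3 under carbene catalysis with {[2,5-bis(benzyloxy)phenyl]ethynyl}(phenyl)iodonium tosylate A4, close ring C with an amine to give 2-[2,5-bis(benzyloxy)phenyl]-5,6,7,8-tetramethoxy-4H-chromen-4-one A5, and finish by treating A5 with BCl3.
The first weak point would be the bromination, CuBr-mediated methoxylation and silylation on the way from A1 to A3: three steps to add one methoxy group, beside a 5-methoxy group that must be cleaved again at the end.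
The second would be the carbene-catalysed acyl–alkynyl union of A3 and A4: an untested coupling of a di-ortho-substituted, electron-rich aldehyde with an oxidation-prone iodonium salt, at the point where both fragments meet.
The third would be the last step on A5: BCl3 would have to cleave two benzyl ethers and exactly one of four methyl ethers on the most precious material, with the 6-methoxy group and the hydroquinone ring exposed.

**Plan of the new route**
The retrosynthesis cuts ring A itself, at C4a–C5 and C8–C8a. C5, C6, C7 and C8 with their four oxygens are the four carbons of dimethyl squarate, and C4a=C8a is the C5=C6 enol-ether double bond of a 2-aryl-4H-pyran-4-one.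
Ring B is bought (gentisic acid), ring C is made first (enolate acylation, then cyclisation), and ring A arises last, by 4π opening and 6π closure of a 4-pyranonyl-4-methoxycyclobutenone.
The feature that allows this is the para pair O5/O8 on ring A: the ketene oxygen becomes the free 5-OH, chelated to C4=O, and the carbinol oxygen, methylated beforehand, becomes 8-OMe.
Hence no arene is methoxylated, no acyl–alkynyl coupling is needed and no methyl ether is ever cleaved; the last step is a neutral hydrogenolysis.

Key step: step 5

Remark: 10, 11 and 13 are racemic; their stereocentres vanish in step 5 and the target has none.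

Step 1
Reactants: 1 2,5-dihydroxybenzoic acid (gentisic acid)
Product: 3 2,5-bis(benzyloxy)benzoic acid, via benzyl 2,5-bis(benzyloxy)benzoate 2 (not isolated)
Conditions: BnBr (3.3 equiv), K2CO3, DMF, 60 °C, N2; then NaOH, MeOH–H2O, 70 °C; HCl to pH 2
Reagents that add atoms: benzyl bromide, BrCc1ccccc1; sodium hydroxide, [Na+].[OH-]
Why: Williamson benzylation of both phenols and of the carboxylate, followed by saponification of the benzyl ester alone by acyl–oxygen cleavage, run under nitrogen because the hydroquinone oxidises in base and air.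

Step 2
Reactants: 3 2,5-bis(benzyloxy)benzoic acid; 4 (3E)-4-methoxybut-3-en-2-one
Product: 7 2-[2,5-bis(benzyloxy)phenyl]-4H-pyran-4-one, via 2,5-bis(benzyloxy)benzoyl chloride 5 (not isolated), via methoxyenone diketone 6 (not isolated)
Conditions: (COCl)2, DMF (cat.), CH2Cl2, 0 °C → rt, evaporate; 4 (2.2 equiv), LiN(SiMe3)2 (2.2 equiv), THF, −78 °C, then 5, −78 → −20 °C; 1 M HCl; CF3CO2H (cat.), toluene, rt → 50 °C
Reagents that add atoms: none
Why: Claisen-type C-acylation of the kinetic lithium enolate of the beta-methoxy enone by the aroyl chloride (the second enolate equivalent takes up the acidic diketone proton), then acid-catalysed 6-endo addition of the aryl-ketone enol oxygen to the methoxyenone with loss of methanol, a known route to 2-substituted 4-pyranones that closes ring C.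

Step 3
Reactants: 7 2-[2,5-bis(benzyloxy)phenyl]-4H-pyran-4-one; 8 dimethyl squarate (3,4-dimethoxycyclobut-3-ene-1,2-dione)
Product: 10 4-{6-[2,5-bis(benzyloxy)phenyl]-4-oxo-4H-pyran-2-yl}-4-hydroxy-2,3-dimethoxycyclobut-2-en-1-one (racemic), via magnesiated pyranone 9 (not isolated)
Conditions: BF3·OEt2 (1.1 equiv), THF, −40 °C; TMPMgCl·LiCl (1.2 equiv; TMP = 2,2,6,6-tetramethylpiperidide), −40 °C, 30 min; cannulate into 8 (1.5 equiv), THF, −78 → −40 °C; aq NH4Cl
Reagents that add atoms: none
Why: Proposed new method: BF3 bound to the carbonyl oxygen should make the pyranone pyrylium-like, raise the acidity of the C–H next to the ring oxygen and occupy the only site from which the TMP base could be guided to C3 or C5, so that the hindered base removes the C6–H, the only ring C–H alpha to the ring oxygen, to give the in-plane alpha-alkoxyvinyl carbanion 9, which has no leaving group on the neighbouring carbon and so cannot open the ring, and 9 should add 1,2 to one of the two equivalent strained carbonyl groups of 8 to give the tertiary alkoxide; the closest known reactions are the site-selective C2 or C3 metalation of chromones and 4-quinolones with TMPMgCl·LiCl and TMPZnCl·LiCl (where a Lewis acid decides the site), the BF3-triggered alpha-metalation of pyridines, and the 1,2-addition of alpha-lithiated cyclic enol ethers and heteroaryllithiums to dialkyl squarates, and what is new is a metalated monocyclic 4-pyranone as the nucleophile toward a squarate.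

Step 4
Reactants: 10 4-{6-[2,5-bis(benzyloxy)phenyl]-4-oxo-4H-pyran-2-yl}-4-hydroxy-2,3-dimethoxycyclobut-2-en-1-one
Product: 11 4-{6-[2,5-bis(benzyloxy)phenyl]-4-oxo-4H-pyran-2-yl}-2,3,4-trimethoxycyclobut-2-en-1-one (racemic)
Conditions: MeI (10 equiv), Ag2O (2 equiv), 4 Å MS, MeCN, rt, dark
Reagents that add atoms: iodomethane, CI
Why: Ag2O-promoted O-methylation of the tertiary carbinol under non-basic conditions, the usual protection of 4-hydroxycyclobutenones, which avoids alkoxide-driven ring cleavage and decides, before ring A exists, that O8 and not O5 will carry the methyl group.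

Step 5
Reactants: 11 4-{6-[2,5-bis(benzyloxy)phenyl]-4-oxo-4H-pyran-2-yl}-2,3,4-trimethoxycyclobut-2-en-1-one
Product: 14 2-[2,5-bis(benzyloxy)phenyl]-5-hydroxy-6,7,8-trimethoxy-4H-chromen-4-one, via dienylketene 12 (not isolated), via cyclohexadienone 13 (not isolated)
Conditions: p-xylene (0.02 M, degassed), 138 °C, N2
Reagents that add atoms: none
Why: Heating should open cyclobutenone 11 by conrotatory 4π electrocyclic cleavage of its C1–C4 bond, and because the C4 methoxy donor rotates outward the pyranonyl group turns inward to give the (Z)-dienylketene 12 with the ketene carbon next to the pyranone C5–H (pyranone numbered as in 7). A 6π electrocyclisation of the ketene C=C, the central C=C and the pyranone C5=C6 bond should then form the C4a–C5 bond of the flavone and close ring A (six-membered carbocycle, disrotatory 6π closure, fused to ring C) as cyclohexadienone 13, whose C4a–H lies between two carbonyl groups and shifts to oxygen to give the aromatic, hydrogen-bonded 5-hydroxychromone 14. The closest known reaction is the Moore rearrangement of 4-aryl-, 4-heteroaryl- and 4-alkenyl-4-alkoxycyclobutenones, including those made from cyclic enol ethers, to hydroquinone mono-ethers. No stereocentre remains, since the racemic centres of 11 and 13 are destroyed on aromatisation. The step needs two selectivities and the substrate secures both: closure can occur only at pyranone C5 because C6 is the point of attachment, and the free phenol can arise only at C5 of the flavone because that oxygen is the ketene oxygen while O8 already carries its methyl group.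

Step 6
Reactants: 14 2-[2,5-bis(benzyloxy)phenyl]-5-hydroxy-6,7,8-trimethoxy-4H-chromen-4-one
Product: 15 2-(2,5-dihydroxyphenyl)-5-hydroxy-6,7,8-trimethoxy-4H-chromen-4-one (5,2',5'-trihydroxy-6,7,8-trimethoxyflavone)
Conditions: H2 (1 atm), Pd/C (10 wt % Pd on carbon), EtOAc–MeOH, rt; filtered under N2
Reagents that add atoms: none
Why: Catalytic hydrogenolysis of the two aryl benzyl ethers under neutral conditions, which should leave the three methyl ethers and the cross-conjugated C2=C3 bond of the chromone untouched if stopped after two equivalents of hydrogen.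

**Compound list**
1 | 2,5-dihydroxybenzoic acid | O=C(O)c1cc(O)ccc1O | starting material
2 | benzyl 2,5-bis(benzyloxy)benzoate | O=C(OCc1ccccc1)c1cc(OCc2ccccc2)ccc1OCc1ccccc1 | intermediate, not isolated
3 | 2,5-bis(benzyloxy)benzoic acid | O=C(O)c1cc(OCc2ccccc2)ccc1OCc1ccccc1 | intermediate
4 | (3E)-4-methoxybut-3-en-2-one | CO/C=C/C(C)=O | starting material
5 | 2,5-bis(benzyloxy)benzoyl chloride | O=C(Cl)c1cc(OCc2ccccc2)ccc1OCc1ccccc1 | intermediate, not isolated
6 | (4E)-1-[2,5-bis(benzyloxy)phenyl]-5-methoxypent-4-ene-1,3-dione (drawn as the diketo tautomer) | CO/C=C/C(=O)CC(=O)c1cc(OCc2ccccc2)ccc1OCc1ccccc1 | intermediate, not isolated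
7 | 2-[2,5-bis(benzyloxy)phenyl]-4H-pyran-4-one | O=c1cc(-c2cc(OCc3ccccc3)ccc2OCc2ccccc2)occ1 | intermediate
8 | dimethyl squarate (3,4-dimethoxycyclobut-3-ene-1,2-dione) | COC1=C(OC)C(=O)C1=O | starting material
9 | {6-[2,5-bis(benzyloxy)phenyl]-4-oxo-4H-pyran-2-yl}magnesium chloride (as its LiCl and BF3 complex) | O=c1cc(-c2cc(OCc3ccccc3)ccc2OCc2ccccc2)oc([Mg]Cl)c1 | intermediate, not isolated
10 | 4-{6-[2,5-bis(benzyloxy)phenyl]-4-oxo-4H-pyran-2-yl}-4-hydroxy-2,3-dimethoxycyclobut-2-en-1-one (racemic) | COC1=C(OC)C(O)(c2cc(=O)cc(-c3cc(OCc4ccccc4)ccc3OCc3ccccc3)o2)C1=O | intermediate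
11 | 4-{6-[2,5-bis(benzyloxy)phenyl]-4-oxo-4H-pyran-2-yl}-2,3,4-trimethoxycyclobut-2-en-1-one (racemic) | COC1=C(OC)C(OC)(c2cc(=O)cc(-c3cc(OCc4ccccc4)ccc3OCc3ccccc3)o2)C1=O | intermediate
12 | (3Z)-4-{6-[2,5-bis(benzyloxy)phenyl]-4-oxo-4H-pyran-2-yl}-2,3,4-trimethoxybuta-1,3-dien-1-one | O=C=C(OC)/C(OC)=C(OC)\c1cc(=O)cc(-c2cc(OCc3ccccc3)ccc2OCc2ccccc2)o1 | intermediate, not isolated
13 | 2-[2,5-bis(benzyloxy)phenyl]-6,7,8-trimethoxy-4aH-chromene-4,5-dione (racemic) | O=C1C(OC)=C(OC)C(OC)=C2OC(-c3cc(OCc4ccccc4)ccc3OCc3ccccc3)=CC(=O)C12 | intermediate, not isolated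
14 | 2-[2,5-bis(benzyloxy)phenyl]-5-hydroxy-6,7,8-trimethoxy-4H-chromen-4-one | COc1c(OC)c(O)c2c(=O)cc(-c3cc(OCc4ccccc4)ccc3OCc3ccccc3)oc2c1OC | intermediate
15 | 2-(2,5-dihydroxyphenyl)-5-hydroxy-6,7,8-trimethoxy-4H-chromen-4-one (5,2',5'-trihydroxy-6,7,8-trimethoxyflavone) | COc1c(OC)c(O)c2c(=O)cc(-c3cc(O)ccc3O)oc2c1OC | target

Total step count: 6. Longest linear sequence: 6 steps (1 → 15).

**Steps most likely to fail**

Step 3 (proposed new method). The base may be delivered to C5 or C3 instead of C6, the magnesiated pyranone may attack a second pyranone molecule, or its addition to the squarate may be too slow. The fallback uses only known chemistry and gives up the ring order: ring A would be brought in ready-made and ring C closed at oxygen by the diketone route of the Baker–Venkataraman type. It sets out from 5. Purchased 1-(2-hydroxy-3,4,5,6-tetramethoxyphenyl)ethan-1-one F1 would be demethylated with BCl3 (CH2Cl2, −78 → 0 °C) at the methoxy group ortho to the acetyl group, by chelation, to the symmetric 1-(2,6-dihydroxy-3,4,5-trimethoxyphenyl)ethan-1-one F2. Its polylithium salt (LiN(SiMe3)2, 4 equiv, THF, −78 °C) would be C-acylated with 5 to 1-[2,5-bis(benzyloxy)phenyl]-3-(2,6-dihydroxy-3,4,5-trimethoxyphenyl)propane-1,3-dione F3. TsOH in warm toluene would then close ring C on either of the two equivalent hydroxyl groups. The detour comes back to the route at 14, and steps 4 and 5 would then not be run.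

Step 5 (key step). The ketene may be diverted (dimerisation, capture by traces of water) if closure onto the cross-conjugated C5=C6 bond is slow at the temperature the methyl ether needs, and the electron-rich product may oxidise in hot solvent. The fallback sets out from 10 and leaves out step 4. The unprotected carbinol 10, the classic substrate of this ring expansion, would be heated in toluene at 110 °C under N2 to the hydroquinone 2-[2,5-bis(benzyloxy)phenyl]-5,8-dihydroxy-6,7-dimethoxy-4H-chromen-4-one F4. Me2SO4 (1.05 equiv) and K2CO3 in acetone under N2 would then methylate only the 8-OH, because the 5-OH is held in the chelate with C4=O. The detour comes back at 14. This variant would give the same F4 whichever end of the pyranone C5=C6 bond carries the cyclobutenone.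

Step 2. The enolate may be acylated at oxygen or twice, and enone 4 may polymerise under base. The fallback sets out from 5 and builds ring C by cycloaddition instead. Reduction with LiAlH(OtBu)3 (THF, −78 °C) would give 2,5-bis(benzyloxy)benzaldehyde F5. A hetero-Diels–Alder reaction with 1-methoxy-3-(trimethylsilyloxy)buta-1,3-diene (BF3·OEt2, CH2Cl2, −78 °C; then CF3CO2H) would give racemic 2-[2,5-bis(benzyloxy)phenyl]-2,3-dihydro-4H-pyran-4-one F6. Saegusa–Ito dehydrogenation (LiN(SiMe3)2, Me3SiCl; then Pd(OAc)2, MeCN) would aromatise the partly saturated ring. The detour comes back at 7.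

**Further compounds**
F1 | step 3 | 1-(2-hydroxy-3,4,5,6-tetramethoxyphenyl)ethan-1-one (purchased) | CC(=O)c1c(O)c(OC)c(OC)c(OC)c1OC
F2 | step 3 | 1-(2,6-dihydroxy-3,4,5-trimethoxyphenyl)ethan-1-one | CC(=O)c1c(O)c(OC)c(OC)c(OC)c1O
F3 | step 3 | 1-[2,5-bis(benzyloxy)phenyl]-3-(2,6-dihydroxy-3,4,5-trimethoxyphenyl)propane-1,3-dione | O=C(CC(=O)c1c(O)c(OC)c(OC)c(OC)c1O)c1cc(OCc2ccccc2)ccc1OCc1ccccc1
F4 | step 5 | 2-[2,5-bis(benzyloxy)phenyl]-5,8-dihydroxy-6,7-dimethoxy-4H-chromen-4-one | COc1c(OC)c(O)c2c(=O)cc(-c3cc(OCc4ccccc4)ccc3OCc3ccccc3)oc2c1O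
F5 | step 2 | 2,5-bis(benzyloxy)benzaldehyde | O=Cc1cc(OCc2ccccc2)ccc1OCc1ccccc1
F6 | step 2 | 2-[2,5-bis(benzyloxy)phenyl]-2,3-dihydro-4H-pyran-4-one (racemic) | O=C1CC(c2cc(OCc3ccccc3)ccc2OCc2ccccc2)OC=C1
A1 | direct plan | 3,4,5-trimethoxyphenol | COc1cc(O)cc(OC)c1OC
A2 | direct plan | 2-hydroxy-3,4,5,6-tetramethoxybenzaldehyde | O=Cc1c(O)c(OC)c(OC)c(OC)c1OC
A3 | direct plan | 2-[(tert-butyldimethylsilyl)oxy]-3,4,5,6-tetramethoxybenzaldehyde | O=Cc1c(O[Si](C)(C)C(C)(C)C)c(OC)c(OC)c(OC)c1OC
A4 | direct plan | {[2,5-bis(benzyloxy)phenyl]ethynyl}(phenyl)iodonium 4-methylbenzenesulfonate | Cc1ccc(cc1)S(=O)(=O)[O-].c1ccc(cc1)[I+]C#Cc1cc(OCc2ccccc2)ccc1OCc1ccccc1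
A5 | direct plan | 2-[2,5-bis(benzyloxy)phenyl]-5,6,7,8-tetramethoxy-4H-chromen-4-one | COc1c(OC)c(OC)c2c(=O)cc(-c3cc(OCc4ccccc4)ccc3OCc3ccccc3)oc2c1OC
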